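Assumption: a one-pot sequence that ends in one isolated product counts as one step, and compound numbers follow the forward route.

**Retrosynthetic overview**
- The ring alkene is made last: reductive 1,3-transposition (hydride, then retro-ene loss of N2) of an α,β-unsaturated tosylhydrazone turns the carbonyl carbon of a carvone-type enone into the ring =CH.
- Key disconnection: the pyranone C3–cyclohexenyl C1 bond, made by conjugate addition of the pyranone C3 donor to an azoalkene, an enolonium equivalent of the enone α'-carbon. Two α-carbons that are both donors in normal polarity are joined (masked 1,4-dicarbonyl), and the trans relationship to isopropyl is set here.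
- Azoalkene ⇐ α'-chloro enone ⇐ (S)-carvotanacetone ⇐ (S)-(+)-carvone, the only source of chirality.
- Pyranone partner ⇐ triacetic acid lactone + benzaldehyde by vinylogous aldol condensation.
- Ring order: no ring is built; the carbocycle comes from carvone and the pyranone ring from triacetic acid lactone.

**Route**

Step 1
Reactants: 1 4-hydroxy-6-methyl-2H-pyran-2-one (triacetic acid lactone); 2 benzaldehyde
Product: 5 4-hydroxy-6-[(E)-2-phenylethenyl]-2H-pyran-2-one, via dilithio dianion 3 (not isolated), via aldol adduct 4 (not isolated)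
Conditions: LiN(iPr)2 (2.3 equiv), THF, −78 °C; then 2, −78 to 0 °C; then 3 M HCl, 50 °C
Reagents that add atoms: none
Why: Vinylogous aldol condensation: the O,C-dianion adds through its 6-CH2 carbon to benzaldehyde and the benzylic alcohol dehydrates under acid to the conjugated, thermodynamically preferred E-alkene; no stereocentre is formed.

Step 2
Reactants: 6 (S)-(+)-carvone
Product: 7 (5S)-2-methyl-5-(propan-2-yl)cyclohex-2-en-1-one ((S)-carvotanacetone)
Conditions: H2 (1 atm), RhCl(PPh3)3 (1 mol %), benzene, rt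
Reagents that add atoms: none
Why: Homogeneous hydrogenation with RhCl(PPh3)3 reduces only the unhindered 1,1-disubstituted isopropenyl alkene and leaves the conjugated trisubstituted enone, so the C5 stereocentre of carvone is carried over unchanged (still S).

Step 3
Reactants: 7 (S)-carvotanacetone
Product: 9 (5R,6RS)-6-chloro-2-methyl-5-(propan-2-yl)cyclohex-2-en-1-one, via lithium dienolate 8 (not isolated)
Conditions: LiN(iPr)2 (1.1 equiv), THF, −78 °C; then TsCl (1.1 equiv), −78 to −20 °C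
Reagents that add atoms: p-toluenesulfonyl chloride (TsCl), Cc1ccc(cc1)S(=O)(=O)Cl
Why: Enolate α-chlorination: kinetic α'-deprotonation gives the cross-conjugated dienolate, which takes Cl+ from TsCl at C6; the C6 configuration is erased in step 4, and C5 keeps its geometry (its descriptor changes to R only because C6 now outranks isopropyl).

Step 4
Reactants: 9 (5R,6RS)-6-chloro-2-methyl-5-(propan-2-yl)cyclohex-2-en-1-one; 5 4-hydroxy-6-[(E)-2-phenylethenyl]-2H-pyran-2-one
Product: 12 N'-[(5R,6S)-6-{4-hydroxy-2-oxo-6-[(E)-2-phenylethenyl]-2H-pyran-3-yl}-2-methyl-5-(propan-2-yl)cyclohex-2-en-1-ylidene]-4-methylbenzenesulfonohydrazide, via chloro tosylhydrazone 10 (not isolated), via azoalkene 11 (not isolated)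
Conditions: TsNHNH2 (1.0 equiv), THF, 0 °C to rt; then added slowly to 5 (1.2 equiv), Na2CO3 (2.5 equiv), THF–MeCN, 0 °C to rt
Reagents that add atoms: p-toluenesulfonohydrazide (TsNHNH2), Cc1ccc(cc1)S(=O)(=O)NN
Why: Hydrazone formation, base-induced 1,4-elimination of HCl to the azoalkene (1,2-diaza-1,3-diene, an enolonium equivalent of the ketone α'-carbon) and Michael addition of pyranone C3 to it join two normally nucleophilic α-carbons; attack anti to the neighbouring isopropyl group sets the new centre trans (6S), and because this C–H stays epimerisable α to C=N the trans isomer is also reached by equilibration.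

Step 5
Reactants: 12 the trans tosylhydrazone from step 4
Product: 15 4-hydroxy-3-[(1R,6R)-3-methyl-6-(propan-2-yl)cyclohex-2-en-1-yl]-6-[(E)-2-phenylethenyl]-2H-pyran-2-one, via allylic tosylhydrazine 13 (not isolated), via allylic diazene 14 (not isolated)
Conditions: catecholborane (3 equiv), CHCl3, 0 °C to rt; then NaOAc·3H2O, 60 °C
Reagents that add atoms: none
Why: Kabalka-type reductive 1,3-transposition of an enone tosylhydrazone: hydride adds to the C=N carbon, acetate-promoted loss of p-toluenesulfinate gives the allylic diazene, and its retro-ene loss of N2 delivers H to the former β-carbon and moves the alkene regiospecifically to the methyl-bearing position next to the pyranone-bearing carbon; neither stereocentre is touched, giving the (1R,6R) target.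

**Compound list**

1 | 4-hydroxy-6-methyl-2H-pyran-2-one (triacetic acid lactone) | Cc1cc(O)cc(=O)o1 | starting material
2 | benzaldehyde | O=Cc1ccccc1 | starting material
3 | dilithium dianion of 1 (4-olate and 6-CH2 carbanion) | [Li+].[Li+].[CH2-]c1cc([O-])cc(=O)o1 | intermediate
4 | 4-hydroxy-6-(2-hydroxy-2-phenylethyl)-2H-pyran-2-one (racemic aldol adduct) | OC(Cc1cc(O)cc(=O)o1)c1ccccc1 | intermediate
5 | 4-hydroxy-6-[(E)-2-phenylethenyl]-2H-pyran-2-one | O=c1cc(O)cc(/C=C/c2ccccc2)o1 | intermediate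
6 | (S)-(+)-carvone, (5S)-2-methyl-5-(prop-1-en-2-yl)cyclohex-2-en-1-one | CC1=CC[C@@H](CC1=O)C(C)=C | starting material
7 | (S)-carvotanacetone, (5S)-2-methyl-5-(propan-2-yl)cyclohex-2-en-1-one | CC1=CC[C@@H](CC1=O)C(C)C | intermediate
8 | lithium (3R)-6-methyl-3-(propan-2-yl)cyclohexa-1,5-dien-1-olate (cross-conjugated dienolate of 7) | CC1=CC[C@H](C(C)C)C=C1[O-].[Li+] | intermediate
9 | (5R,6RS)-6-chloro-2-methyl-5-(propan-2-yl)cyclohex-2-en-1-one (C6 epimers) | CC1=CC[C@H](C(C)C)C(Cl)C1=O | intermediate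
10 | N'-[(5R,6RS)-6-chloro-2-methyl-5-(propan-2-yl)cyclohex-2-en-1-ylidene]-4-methylbenzenesulfonohydrazide | CC1=CC[C@H](C(C)C)C(Cl)C1=NNS(=O)(=O)c1ccc(C)cc1 | intermediate
11 | (E)-1-[(3R)-6-methyl-3-(propan-2-yl)cyclohexa-1,5-dien-1-yl]-2-(4-methylbenzenesulfonyl)diazene (azoalkene) | CC1=CC[C@H](C(C)C)C=C1/N=N/S(=O)(=O)c1ccc(C)cc1 | intermediate
12 | N'-[(5R,6S)-6-{4-hydroxy-2-oxo-6-[(E)-2-phenylethenyl]-2H-pyran-3-yl}-2-methyl-5-(propan-2-yl)cyclohex-2-en-1-ylidene]-4-methylbenzenesulfonohydrazide (pyranone trans to isopropyl) | CC1=CC[C@H](C(C)C)[C@@H](c2c(O)cc(/C=C/c3ccccc3)oc2=O)C1=NNS(=O)(=O)c1ccc(C)cc1 | intermediate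
13 | N'-[(1RS,5R,6S)-6-{4-hydroxy-2-oxo-6-[(E)-2-phenylethenyl]-2H-pyran-3-yl}-2-methyl-5-(propan-2-yl)cyclohex-2-en-1-yl]-4-methylbenzenesulfonohydrazide (drawn as the free N–H form; C1 epimers) | CC1=CC[C@H](C(C)C)[C@@H](c2c(O)cc(/C=C/c3ccccc3)oc2=O)C1NNS(=O)(=O)c1ccc(C)cc1 | intermediate
14 | [(1RS,5R,6S)-6-{4-hydroxy-2-oxo-6-[(E)-2-phenylethenyl]-2H-pyran-3-yl}-2-methyl-5-(propan-2-yl)cyclohex-2-en-1-yl]diazene | CC1=CC[C@H](C(C)C)[C@@H](c2c(O)cc(/C=C/c3ccccc3)oc2=O)C1N=N | intermediate
15 | 4-hydroxy-3-[(1R,6R)-3-methyl-6-(propan-2-yl)cyclohex-2-en-1-yl]-6-[(E)-2-phenylethenyl]-2H-pyran-2-one | CC1=C[C@H](c2c(O)cc(/C=C/c3ccccc3)oc2=O)[C@@H](C(C)C)CC1 | target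

**Step count and risks**

Total steps: 5. Longest linear sequence: 4 steps (6 → 7 → 9 → 12 → 15); step 1 is the convergent branch.

Most likely to fail, step 4 (key coupling). The cross-conjugated azoalkene 11 can tautomerise towards an aromatic N-aryl-N'-tosylhydrazine, and the pyranone anion can react at oxygen. The fallback moves the polarity reversal from the hydrazone level to the ketone level; it sets out from 7 (and uses 5) and comes back at 12. 7 is silylated (LiN(iPr)2, Me3SiCl, THF, −78 °C) to the cross-conjugated silyl dienol ether trimethyl{[(3R)-6-methyl-3-(propan-2-yl)cyclohexa-1,5-dien-1-yl]oxy}silane F1. F1 is oxidised with PhI(OAc)2/BF3·OEt2 (CH2Cl2, −78 °C) to the O-bound acetoxy(phenyl)iodanyl enol ether F2, an enolonium species of trivalent iodine. The silyl enol ether of 5, 4-[(trimethylsilyl)oxy]-6-[(E)-2-phenylethenyl]-2H-pyran-2-one F3 (from 5 and N,O-bis(trimethylsilyl)acetamide), attacks C6 of F2 through its C3 and gives after work-up the trans ketone (5R,6S)-6-{4-hydroxy-2-oxo-6-[(E)-2-phenylethenyl]-2H-pyran-3-yl}-2-methyl-5-(propan-2-yl)cyclohex-2-en-1-one F4. Condensation of F4 with TsNHNH2 (pyridine, EtOH, rt, buffered to avoid furan formation) gives 12.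

Second, step 5 (reductive transposition). The borane may attack the styryl dienyl lactone, or the hindered C=N may reduce slowly. The fallback installs the styryl group last; it sets out from 9 (with 1 and 2) and comes back at 15. Step 4 is run with 1 in place of 5 to give N'-[(5R,6S)-6-(4-hydroxy-6-methyl-2-oxo-2H-pyran-3-yl)-2-methyl-5-(propan-2-yl)cyclohex-2-en-1-ylidene]-4-methylbenzenesulfonohydrazide F5. The same catecholborane/NaOAc·3H2O transposition on F5, which carries no styryl group, gives 4-hydroxy-6-methyl-3-[(1R,6R)-3-methyl-6-(propan-2-yl)cyclohex-2-en-1-yl]-2H-pyran-2-one F6. Double deprotonation of F6 with LiN(iPr)2 and addition to 2 gives the aldol 4-hydroxy-6-(2-hydroxy-2-phenylethyl)-3-[(1R,6R)-3-methyl-6-(propan-2-yl)cyclohex-2-en-1-yl]-2H-pyran-2-one F7, and dehydration of F7 (cat. TsOH, toluene, 50 °C) gives 15.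

Third, step 3 (α'-chlorination). Over-chlorination or loss of HCl with aromatisation to the phenol can erode 9. The fallback replaces enolate chlorination by radical α'-oxidation; it sets out from 7 and comes back at 11. Mn(OAc)3·2H2O (benzene, reflux) converts 7 into (5R,6RS)-6-acetoxy-2-methyl-5-(propan-2-yl)cyclohex-2-en-1-one F8. TsNHNH2 (THF, rt) gives its tosylhydrazone N'-[(5R,6RS)-6-acetoxy-2-methyl-5-(propan-2-yl)cyclohex-2-en-1-ylidene]-4-methylbenzenesulfonohydrazide F9. Cs2CO3 in MeCN, with 5 present, eliminates acetate from F9 to give azoalkene 11, which is trapped as in step 4.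

**Further compounds**

F1 | step 4 | trimethyl{[(3R)-6-methyl-3-(propan-2-yl)cyclohexa-1,5-dien-1-yl]oxy}silane | CC1=CC[C@H](C(C)C)C=C1O[Si](C)(C)C
F2 | step 4 | O-bound acetoxy(phenyl)iodanyl enol ether of 7 (enolonium species) | CC1=CC[C@H](C(C)C)C=C1O[I](OC(C)=O)c1ccccc1
F3 | step 4 | 4-[(trimethylsilyl)oxy]-6-[(E)-2-phenylethenyl]-2H-pyran-2-one | C[Si](C)(C)Oc1cc(/C=C/c2ccccc2)oc(=O)c1
F4 | step 4 | (5R,6S)-6-{4-hydroxy-2-oxo-6-[(E)-2-phenylethenyl]-2H-pyran-3-yl}-2-methyl-5-(propan-2-yl)cyclohex-2-en-1-one | CC1=CC[C@H](C(C)C)[C@@H](c2c(O)cc(/C=C/c3ccccc3)oc2=O)C1=O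
F5 | step 5 | N'-[(5R,6S)-6-(4-hydroxy-6-methyl-2-oxo-2H-pyran-3-yl)-2-methyl-5-(propan-2-yl)cyclohex-2-en-1-ylidene]-4-methylbenzenesulfonohydrazide | CC1=CC[C@H](C(C)C)[C@@H](c2c(O)cc(C)oc2=O)C1=NNS(=O)(=O)c1ccc(C)cc1
F6 | step 5 | 4-hydroxy-6-methyl-3-[(1R,6R)-3-methyl-6-(propan-2-yl)cyclohex-2-en-1-yl]-2H-pyran-2-one | CC1=C[C@H](c2c(O)cc(C)oc2=O)[C@@H](C(C)C)CC1
F7 | step 5 | 4-hydroxy-6-(2-hydroxy-2-phenylethyl)-3-[(1R,6R)-3-methyl-6-(propan-2-yl)cyclohex-2-en-1-yl]-2H-pyran-2-one (carbinol epimers) | CC1=C[C@H](c2c(O)cc(CC(O)c3ccccc3)oc2=O)[C@@H](C(C)C)CC1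
F8 | step 3 | (5R,6RS)-6-acetoxy-2-methyl-5-(propan-2-yl)cyclohex-2-en-1-one | CC1=CC[C@H](C(C)C)C(OC(C)=O)C1=O
F9 | step 3 | N'-[(5R,6RS)-6-acetoxy-2-methyl-5-(propan-2-yl)cyclohex-2-en-1-ylidene]-4-methylbenzenesulfonohydrazide | CC1=CC[C@H](C(C)C)C(OC(C)=O)C1=NNS(=O)(=O)c1ccc(C)cc1
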